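**Target:** 17, 5,7-dihydroxy-3-(2,4-dihydroxyphenyl)-6,8-bis(3-methylbut-2-enyl)-4H-chromen-4-one (C25H26O6, achiral).

## The problem

Compound 17 is a 3-arylchromen-4-one: ring A (a phloroglucinol) is fused to the pyranone ring C through C4a and C8a, and ring B (a resorcinol) hangs on C3. Ring A is hexasubstituted (O1, C4, 5-OH, 6-prenyl, 7-OH, 8-prenyl), so the positions of both prenyl groups must be fixed beyond doubt, which direct C-prenylation of a finished polyphenol cannot deliver. The molecule has no stereocentre, so nothing needs to be controlled in the end, and any stereocentre that appears on the way only has to be erasable. The fragile parts are the two trisubstituted olefins, which rule out hydrogenolysis, electrophilic halogen and strong oxidants and which protic acid can close onto the neighbouring 5- and 7-hydroxyls as dimethylchromans; the four phenols; and the 2'-hydroxyl, which sits within reach of C2. Ring C holds one carbon that is bonded to neither aryl ring: C2, a lone CH between O1 and C3 at the oxidation level of formate. That carbon can be the methylene of a methoxymethyl (MOM) ether already on the ring A oxygen that becomes O1, so that O1–C2 exists from the protection step and only C2–C3 has to be made. Ring A has three identical oxygens and two identical prenyl groups, so the two acetals ortho to the carbonyl are equivalent: whichever reacts, the same chromanone forms and the other acetal is left as the 5-O protecting group.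

## Retrosynthesis

**17 back to 15.** The four O–H bonds are traced to two silyl ethers on ring B (16) and two MOM ethers on ring A, and the C2=C3 double bond to the saturated 2-methoxychroman-4-one 15, in which C2 carries a methoxy group and C3 a hydrogen. Splitting the protecting groups by ring lets one short acid treatment do three jobs on ring A and ring C (15 to 16), with buffered fluoride for ring B (16 to 17). The forward demand is that the acid performs the 1,2-elimination across C2–C3 and cleaves the two aryl acetals without closing a prenyl group onto a freed phenol.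

**15 back to 14 (the strategic cut, C2–C3).** The neighbouring cuts were weighed first. Cutting O1–C2 is the classical deoxybenzoin route; it needs one ring A oxygen set free selectively and a separate one-carbon reagent. Cutting C3–C1' (cross-coupling or aryl migration) or C4–C4a (acylation) requires a preformed chromone or acid that prenyl groups do not tolerate. Cutting C2–C3 instead leads to the acyclic diazoketone 14, in which every ring A oxygen carries the same protecting group and C2 is already attached to O1. The forward reaction is a rhodium carbene insertion into the acetal C–H bond, and it must beat attack of the carbene on the ether oxygen.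

**14 back to 13.** The diazo group is removed to give the deoxybenzoin 13. The CH2 between an aryl ring and an aroyl group is acidic enough for direct diazo transfer, so no activating group is needed.

**13 back to 7 and 10 (C4–C4a).** The aryl–carbonyl bond is cut to the aryllithium 11, made from arene 7, and the Weinreb amide 10. A Friedel–Crafts or Hoesch acylation would make the same bond but under acid that prenylated phloroglucinols do not survive. The last free position of 7 lies between two MOM ethers and is ideal for directed metalation. The amide stops at the ketone through the chelated adduct 12. The forward demand is that addition outruns enolisation of the arylacetamide.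

**7 back to 1 and 3.** Both aryl–CH2 bonds are cut by iterated directed ortho-metalation and allylation (7 from 5, 5 from 2), and 2 comes from phloroglucinol (1) by threefold methoxymethylation. The MOM group serves three times: directing group, protecting group and source of C2. Prenyl bromide (3) delivers the side chains as prenyl from the start, so no later olefin editing is needed.

**10 back to 8.** The amide 10 comes from 9 by silylation, and 9 from commercial 2,4-dihydroxyphenylacetic acid (8). Ring B carries silyl ethers because they have no C–H bond alpha to oxygen; a MOM group on the 2'-oxygen would offer the carbene a five-membered insertion. Triisopropylsilyl is chosen over smaller silyl groups because it should withstand the amidine base of step 7 and the methanolic acid of step 9.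

## Roads not taken

**Alternative 1:** Both ring A side-chain bonds (C6–CH2 and C8–CH2) are cut back to allyl ethers on a finished isoflavone, 5,7-bis(allyloxy)-3-[2,4-bis(methoxymethoxy)phenyl]-4H-chromen-4-one A1. Heating A1 would move both allyl groups to carbon by Claisen rearrangement and give the diallyl diphenol A2.

- Merits: the isoflavone core is built by routine chemistry before any olefin is present. The rearrangement is regioconvergent, because the 5-O-allyl group has only C6 as a free ortho position and the 7-O-allyl group then ends on C8 (directly or by a para shift).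
- Weak points: the rearrangement delivers allyl, not prenyl, so a double olefin cross-metathesis (second-generation Grubbs catalyst) on a free diphenol must follow. The 5-O-allyl ether needs about 200 °C, where ortho-allylphenols can close to dihydrofurans. Ring A is not fully defined until late.
- Comparison: the key step of this road is textbook pericyclic chemistry and is more certain than an untested C–H insertion. The step count is comparable. The chosen plan sets against it a convergent union of two fragments, prenyl groups installed as such with positions fixed by symmetry, no high-temperature step, no ruthenium step on a polyphenol, and a C2 that costs no extra reagent.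

**Alternative 2:** The C3–C1' bond is made by a biomimetic 1,2-aryl shift of the 2'-hydroxychalcone A3, (E)-1-[2,4-bis(benzyloxy)-6-hydroxyphenyl]-3-[2,4-bis(benzyloxy)phenyl]prop-2-en-1-one. Tl(NO3)3 (trivalent thallium) in methanol with trimethyl orthoformate moves ring B from the beta to the alpha carbon, and acid closes ring C to the tetrabenzyl isoflavone A4.

- Merits: A3 comes from a single aldol condensation. The rearrangement is well documented for oxygenated isoflavones, and it is both shorter and safer than the chosen key step for the bare core.
- Weak points: it solves the wrong half of the problem. Trivalent thallium attacks electron-rich olefins, so the prenyl groups cannot be present. The benzyl ethers of A4 come off by hydrogenolysis, which also forbids prenyl groups. Both prenyl groups would then have to be put on an unprotected polyphenol, where O-alkylation, C6/C8 scrambling and ring B alkylation compete. The reagent is toxic and stoichiometric.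
- Comparison: for the core alone this road is better. The chosen plan has to set against it that ring A is complete before ring C closes and that no oxidant or hydrogenation ever meets the prenyl olefins.

**Alternative 3:** The C4–C4a bond is made by an intramolecular Friedel–Crafts acylation of the enol ether lactone A5, 3-{[3,5-bis(allyloxy)phenoxy]methylene}-2-oxo-2,3-dihydrobenzofuran-6-yl acetate. In P2O5/methanesulfonic acid (Eaton's reagent) or triflic acid, the ring A carbon ortho to the vinylic ether oxygen would attack the lactone carbonyl, close ring C and release the 2'-hydroxyl, giving isoflavone A6.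

- Merits: the lactone both activates the acyl carbon and masks the 2'-oxygen. The symmetric phenoxy ring makes both ortho positions equivalent. Acid cyclisation of beta-aryloxyacrylic acid derivatives to chromones is a close analogy, so the closure is better precedented than the chosen one. No diazo compound or noble metal is needed.
- Weak points: superacid threatens the allyl aryl ethers, the acetate and the enol ether link. Prenyl groups cannot be present, so the Claisen and metathesis steps of alternative 1 follow, plus deacetylation, and the route becomes the longest of the four.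
- Comparison: this road is cheaper in reagents and safer in its ring closure. The chosen plan sets against it neutral conditions that tolerate the finished ring A and a shorter sequence.

Key step: step 8

Remark on the chemistry: compound 15 is drawn as the racemic trans diastereomer; the cis isomer would serve equally, because C2 and C3 both become trigonal in step 9.

## Route

Step 1
Reactants: 1 phloroglucinol (benzene-1,3,5-triol)
Product: 2 1,3,5-tris(methoxymethoxy)benzene
Conditions: NaH (3.3 equiv), MOMCl (3.3 equiv), DMF, 0 °C → rt
Reagents that add atoms: chloromethyl methyl ether, COCCl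
Why: Threefold Williamson-type O-alkylation of the phenoxide by the hard, highly reactive chloromethyl ether, one equivalent per phenol; O-alkylation should dominate over C-alkylation in a dipolar aprotic solvent.

Step 2
Reactants: 2 1,3,5-tris(methoxymethoxy)benzene; 3 prenyl bromide (1-bromo-3-methylbut-2-ene)
Product: 5 1,3,5-tris(methoxymethoxy)-2-(3-methylbut-2-enyl)benzene, via 2,4,6-tris(methoxymethoxy)phenyllithium 4 (not isolated)
Conditions: n-BuLi, THF, 0 °C; CuI (10 mol %), then 3, −78 °C → rt
Reagents that add atoms: none
Why: Directed ortho-metalation removes a proton flanked by two chelating MOM ethers, and copper-catalysed allylic substitution of 3 at its primary carbon (SN2, not SN2') installs the prenyl group.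

Step 3
Reactants: 5 1,3,5-tris(methoxymethoxy)-2-(3-methylbut-2-enyl)benzene; 3 prenyl bromide
Product: 7 1,3,5-tris(methoxymethoxy)-2,4-bis(3-methylbut-2-enyl)benzene, via 2,4,6-tris(methoxymethoxy)-3-(3-methylbut-2-enyl)phenyllithium 6 (not isolated)
Conditions: n-BuLi, THF, 0 °C; CuI (10 mol %), then 3, −78 °C → rt
Reagents that add atoms: none
Why: Second directed ortho-metalation at one of the two equivalent remaining ring positions, each again between two MOM ethers; chelation-controlled ring metalation should outrun deprotonation of the benzylic-allylic CH2 of the first prenyl group, and the allylation then runs as in step 2.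

Step 4
Reactants: 8 2,4-dihydroxyphenylacetic acid
Product: 9 2-(2,4-dihydroxyphenyl)-N-methoxy-N-methylacetamide
Conditions: MeNHOMe·HCl, EDC·HCl, HOBt (cat.), N-methylmorpholine, DMF, 0 °C → rt
Reagents that add atoms: N,O-dimethylhydroxylamine hydrochloride, CNOC.Cl
Why: Carbodiimide amide coupling, which tolerates free phenols; any lactone or aryl ester formed through the ortho hydroxyl is itself an acyl donor and should be opened by the amine to the same amide.

Step 5
Reactants: 9 2-(2,4-dihydroxyphenyl)-N-methoxy-N-methylacetamide
Product: 10 2-[2,4-bis(triisopropylsilyloxy)phenyl]-N-methoxy-N-methylacetamide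
Conditions: TIPSCl, imidazole, DMF, rt
Reagents that add atoms: triisopropylsilyl chloride, CC(C)[Si](Cl)(C(C)C)C(C)C
Why: Imidazole-promoted silylation of both phenols; the silyl ethers carry no C–H bond alpha to oxygen and are robust toward aryllithiums at low temperature, DBU and dilute methanolic acid.

Step 6
Reactants: 7 1,3,5-tris(methoxymethoxy)-2,4-bis(3-methylbut-2-enyl)benzene; 10 2-[2,4-bis(triisopropylsilyloxy)phenyl]-N-methoxy-N-methylacetamide
Product: 13 2-[2,4-bis(triisopropylsilyloxy)phenyl]-1-[2,4,6-tris(methoxymethoxy)-3,5-bis(3-methylbut-2-enyl)phenyl]ethan-1-one, via 2,4,6-tris(methoxymethoxy)-3,5-bis(3-methylbut-2-enyl)phenyllithium 11 (not isolated), via lithium N-methoxy-N-methylhemiaminal alkoxide 12 (not isolated)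
Conditions: n-BuLi (0.95 equiv), THF, 0 °C; 10, −78 → −20 °C; AcOH, −78 °C
Reagents that add atoms: none
Why: Third directed ortho-metalation at the only ring hydrogen left, then Weinreb ketone synthesis: the chelated tetrahedral adduct 12 holds until the acidic quench, so the ketone never meets the aryllithium and over-addition is excluded. A slight deficit of n-BuLi keeps butyllithium away from the amide.

Step 7
Reactants: 13 2-[2,4-bis(triisopropylsilyloxy)phenyl]-1-[2,4,6-tris(methoxymethoxy)-3,5-bis(3-methylbut-2-enyl)phenyl]ethan-1-one
Product: 14 2-diazo-2-[2,4-bis(triisopropylsilyloxy)phenyl]-1-[2,4,6-tris(methoxymethoxy)-3,5-bis(3-methylbut-2-enyl)phenyl]ethan-1-one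
Conditions: p-ABSA, DBU, MeCN (anhydrous), 0 °C → rt
Reagents that add atoms: 4-acetamidobenzenesulfonyl azide, CC(=O)Nc1ccc(cc1)S(=O)(=O)N=[N+]=[N-]
Why: Regitz diazo transfer: the CH2 between aryl and aroyl is acidic enough for DBU, the enolate attacks the terminal nitrogen of the sulfonyl azide, and the triazene collapses to the diazoketone and the sulfonamide.

Step 8
Reactants: 14 2-diazo-2-[2,4-bis(triisopropylsilyloxy)phenyl]-1-[2,4,6-tris(methoxymethoxy)-3,5-bis(3-methylbut-2-enyl)phenyl]ethan-1-one
Product: 15 rac-(2R,3S)-3-[2,4-bis(triisopropylsilyloxy)phenyl]-2-methoxy-5,7-bis(methoxymethoxy)-6,8-bis(3-methylbut-2-enyl)chroman-4-one (trans)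
Conditions: Rh2(OAc)4 (1 mol %), CH2Cl2, slow addition of 14, rt
Reagents that add atoms: none
Why: Proposed new method: Rh2(OAc)4 (a divalent rhodium dimer) should expel N2 from 14 and form an electrophilic aryl- and acyl-substituted rhodium carbene at the future C3. The carbene carbon lies in a six-membered array with the O–CH2–O hydrogens of either ortho MOM ether (equivalent by the symmetry of ring A) and should insert into one of these C–H bonds through a three-centre, hydride-transfer-like transition state, forming C2–C3 and closing ring C at carbon. The closest known reaction types are rhodium carbene C–H insertion alpha to the ether oxygen of ortho-alkoxyaryl diazoketones, which gives chroman-4-ones, and insertion of aryl-substituted carbenes into acetal C–H bonds; the acetal methylene of an aryl MOM ether has not been used in this way. The step needs chemoselectivity for C–H insertion over capture of the carbene by the aryl ether oxygen (five-membered oxonium ylide, then [1,2]-shift to a benzofuranone); the doubly oxygen-activated, hydridic C–H bond, the weak donor ability of an oxygen conjugated to the aroyl ring, and the preference of donor/acceptor carbenes for hydridic C–H bonds should secure it. Other outlets are closed by structure: the prenyl groups are meta to the acyl carbon and could reach the carbene only through a meta-bridged ring, the ring B oxygens carry silyl groups whose C–H bonds are hindered and not activated by oxygen and which could form only a four-membered ylide, and the carbene has no beta hydrogen. C2 and C3 become stereocentres; trans is expected because methoxy and aryl avoid each other in the insertion transition state and because C3 epimerises easily next to the ketone, and the product is racemic since nothing in the system is chiral. Neither centre matters, as both become trigonal in step 9.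

Step 9
Reactants: 15 rac-(2R,3S)-3-[2,4-bis(triisopropylsilyloxy)phenyl]-2-methoxy-5,7-bis(methoxymethoxy)-6,8-bis(3-methylbut-2-enyl)chroman-4-one
Product: 16 3-[2,4-bis(triisopropylsilyloxy)phenyl]-5,7-dihydroxy-6,8-bis(3-methylbut-2-enyl)-4H-chromen-4-one
Conditions: HCl (1.25 M in MeOH), THF, 40 °C
Reagents that add atoms: none
Why: Acid ionises the C2 acetal and loss of the acidic C3 proton gives the chromone (beta-elimination of methanol, as in the dehydration of 2-hydroxyisoflavanones), while acetal exchange with methanol removes the two aryl MOM ethers. Aryl triisopropylsilyl ethers should survive dilute methanolic HCl, and mild temperature and short contact should spare the prenyl groups.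

Step 10
Reactants: 16 3-[2,4-bis(triisopropylsilyloxy)phenyl]-5,7-dihydroxy-6,8-bis(3-methylbut-2-enyl)-4H-chromen-4-one
Product: 17 5,7-dihydroxy-3-(2,4-dihydroxyphenyl)-6,8-bis(3-methylbut-2-enyl)-4H-chromen-4-one
Conditions: Bu4NF, AcOH, THF, 0 °C
Reagents that add atoms: none
Why: Fluoride-driven cleavage of the two aryl silyl ethers (formation of the strong Si–F bond), buffered with acetic acid so that the polyphenol is not exposed to strongly basic phenoxide conditions.

## Compound list

1 | phloroglucinol (benzene-1,3,5-triol) | Oc1cc(O)cc(O)c1 | starting material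
2 | 1,3,5-tris(methoxymethoxy)benzene | COCOc1cc(OCOC)cc(OCOC)c1 | intermediate
3 | prenyl bromide (1-bromo-3-methylbut-2-ene) | CC(C)=CCBr | starting material
4 | 2,4,6-tris(methoxymethoxy)phenyllithium | [Li]c1c(OCOC)cc(OCOC)cc1OCOC | intermediate (not isolated)
5 | 1,3,5-tris(methoxymethoxy)-2-(3-methylbut-2-enyl)benzene | COCOc1cc(OCOC)c(CC=C(C)C)c(OCOC)c1 | intermediate
6 | 2,4,6-tris(methoxymethoxy)-3-(3-methylbut-2-enyl)phenyllithium | [Li]c1c(OCOC)cc(OCOC)c(CC=C(C)C)c1OCOC | intermediate (not isolated)
7 | 1,3,5-tris(methoxymethoxy)-2,4-bis(3-methylbut-2-enyl)benzene | COCOc1cc(OCOC)c(CC=C(C)C)c(OCOC)c1CC=C(C)C | intermediate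
8 | 2,4-dihydroxyphenylacetic acid | OC(=O)Cc1ccc(O)cc1O | starting material
9 | 2-(2,4-dihydroxyphenyl)-N-methoxy-N-methylacetamide | CON(C)C(=O)Cc1ccc(O)cc1O | intermediate
10 | 2-[2,4-bis(triisopropylsilyloxy)phenyl]-N-methoxy-N-methylacetamide | CON(C)C(=O)Cc1ccc(O[Si](C(C)C)(C(C)C)C(C)C)cc1O[Si](C(C)C)(C(C)C)C(C)C | intermediate
11 | 2,4,6-tris(methoxymethoxy)-3,5-bis(3-methylbut-2-enyl)phenyllithium | [Li]c1c(OCOC)c(CC=C(C)C)c(OCOC)c(CC=C(C)C)c1OCOC | intermediate (not isolated)
12 | lithium 2-[2,4-bis(triisopropylsilyloxy)phenyl]-1-[methoxy(methyl)amino]-1-[2,4,6-tris(methoxymethoxy)-3,5-bis(3-methylbut-2-enyl)phenyl]ethan-1-olate (racemic tetrahedral adduct) | [Li]OC(Cc1ccc(O[Si](C(C)C)(C(C)C)C(C)C)cc1O[Si](C(C)C)(C(C)C)C(C)C)(N(C)OC)c1c(OCOC)c(CC=C(C)C)c(OCOC)c(CC=C(C)C)c1OCOC | intermediate (not isolated)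
13 | 2-[2,4-bis(triisopropylsilyloxy)phenyl]-1-[2,4,6-tris(methoxymethoxy)-3,5-bis(3-methylbut-2-enyl)phenyl]ethan-1-one | COCOc1c(CC=C(C)C)c(OCOC)c(CC=C(C)C)c(OCOC)c1C(=O)Cc1ccc(O[Si](C(C)C)(C(C)C)C(C)C)cc1O[Si](C(C)C)(C(C)C)C(C)C | intermediate
14 | 2-diazo-2-[2,4-bis(triisopropylsilyloxy)phenyl]-1-[2,4,6-tris(methoxymethoxy)-3,5-bis(3-methylbut-2-enyl)phenyl]ethan-1-one | COCOc1c(CC=C(C)C)c(OCOC)c(CC=C(C)C)c(OCOC)c1C(=O)C(=[N+]=[N-])c1ccc(O[Si](C(C)C)(C(C)C)C(C)C)cc1O[Si](C(C)C)(C(C)C)C(C)C | intermediate
15 | rac-(2R,3S)-3-[2,4-bis(triisopropylsilyloxy)phenyl]-2-methoxy-5,7-bis(methoxymethoxy)-6,8-bis(3-methylbut-2-enyl)chroman-4-one (trans, racemic; one enantiomer drawn) | CO[C@@H]1Oc2c(CC=C(C)C)c(OCOC)c(CC=C(C)C)c(OCOC)c2C(=O)[C@H]1c1ccc(O[Si](C(C)C)(C(C)C)C(C)C)cc1O[Si](C(C)C)(C(C)C)C(C)C | intermediate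
16 | 3-[2,4-bis(triisopropylsilyloxy)phenyl]-5,7-dihydroxy-6,8-bis(3-methylbut-2-enyl)-4H-chromen-4-one | CC(C)=CCc1c(O)c(CC=C(C)C)c2occ(-c3ccc(O[Si](C(C)C)(C(C)C)C(C)C)cc3O[Si](C(C)C)(C(C)C)C(C)C)c(=O)c2c1O | intermediate
17 | 5,7-dihydroxy-3-(2,4-dihydroxyphenyl)-6,8-bis(3-methylbut-2-enyl)-4H-chromen-4-one | CC(C)=CCc1c(O)c(CC=C(C)C)c2occ(-c3ccc(O)cc3O)c(=O)c2c1O | target

## Step count and least certain steps

Total: 10 steps. Longest linear sequence: 8 steps (1, 2, 3, 6, 7, 8, 9, 10, from phloroglucinol); steps 4 and 5 form the ring B branch.

**Step 8 (key step).** The likeliest failure is diversion of the carbene to the lone pair of the aryl ether oxygen, giving a five-membered oxonium ylide whose methoxymethyl group shifts to carbon. Carbene dimerisation could add to it if the diazoketone accumulates, and insertion into a methine C–H bond of the 2'-O silyl group through a ring of the same size is a lesser risk. Within the step, a more electron-rich or bulkier ligand set (Rh2(NHCOCH3)4, dirhodium tetraacetamidate, or Rh2(O2CCPh3)4, dirhodium tetrakis(triphenylacetate)) and higher dilution are the first remedies. The fallback uses known chemistry and sets out from ketone 13. Heating 13 with N,N-dimethylformamide dimethyl acetal should give the enaminone (E)-2-[2,4-bis(triisopropylsilyloxy)phenyl]-3-(dimethylamino)-1-[2,4,6-tris(methoxymethoxy)-3,5-bis(3-methylbut-2-enyl)phenyl]prop-2-en-1-one F1. Methanolic HCl then removes the MOM groups, a freed ortho phenol adds to the enaminone and expels dimethylamine, and the route is rejoined at 16. In that case C2 comes from the formamide acetal and steps 7 to 9 are bypassed.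

**Step 6.** The likeliest failure is proton transfer in place of addition: the hindered, doubly ortho-substituted aryllithium 11 may deprotonate the acidic benzylic CH2 of amide 10, so that 7 and 10 return on quench. A lesser risk is metalation of a benzylic-allylic CH2 while 11 is formed. The fallback sets out from 10. Reduction with i-Bu2AlH (THF, −78 °C) should give 2-[2,4-bis(triisopropylsilyloxy)phenyl]acetaldehyde F2. Aryllithium 11 is transmetalated with anhydrous CeCl3 to the less basic dichloro[2,4,6-tris(methoxymethoxy)-3,5-bis(3-methylbut-2-enyl)phenyl]cerium F3, which should add to F2 without enolisation to give 2-[2,4-bis(triisopropylsilyloxy)phenyl]-1-[2,4,6-tris(methoxymethoxy)-3,5-bis(3-methylbut-2-enyl)phenyl]ethan-1-ol F4 (racemic). Dess–Martin periodinane oxidises F4 and the route is rejoined at 13.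

**Step 7.** The likeliest failure is incomplete diazo transfer, because the enolate carbon is shielded by an ortho-silyloxyaryl group and a twisted aroyl group; amidine-induced loss or migration of the ortho silyl group is the second risk. The fallback sets out from 13 and replaces direct transfer by deacylative diazo transfer. LiN(SiMe3)2 (THF, −78 °C) and 2,2,2-trifluoroethyl trifluoroacetate should give 2-[2,4-bis(triisopropylsilyloxy)phenyl]-4,4,4-trifluoro-1-[2,4,6-tris(methoxymethoxy)-3,5-bis(3-methylbut-2-enyl)phenyl]butane-1,3-dione F5. Methanesulfonyl azide with Et3N and one equivalent of water in MeCN then transfers the diazo group with loss of the trifluoroacetyl group, and the route is rejoined at 14.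

**Step 9.** The likeliest failure is acid-catalysed addition of a freed 5- or 7-hydroxyl to the neighbouring prenyl double bond (dimethylchroman formation) before the hindered 7-O-MOM group has gone; partial loss of the silyl ethers would also give mixtures. The fallback sets out from 15 and avoids protic acid. DBU in CH2Cl2 should eliminate methanol (E1cB) to 3-[2,4-bis(triisopropylsilyloxy)phenyl]-5,7-bis(methoxymethoxy)-6,8-bis(3-methylbut-2-enyl)-4H-chromen-4-one F6. Me3SiOTf with 2,2'-bipyridyl in MeCN then exchanges the two aryl MOM ethers for trimethylsilyl ethers, giving 3-[2,4-bis(triisopropylsilyloxy)phenyl]-5,7-bis(trimethylsilyloxy)-6,8-bis(3-methylbut-2-enyl)-4H-chromen-4-one F7. Aqueous work-up hydrolyses F7 and the route is rejoined at 16.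

## Further compounds

F1 | step 8 | (E)-2-[2,4-bis(triisopropylsilyloxy)phenyl]-3-(dimethylamino)-1-[2,4,6-tris(methoxymethoxy)-3,5-bis(3-methylbut-2-enyl)phenyl]prop-2-en-1-one | CN(C)/C=C(/C(=O)c1c(OCOC)c(CC=C(C)C)c(OCOC)c(CC=C(C)C)c1OCOC)c1ccc(O[Si](C(C)C)(C(C)C)C(C)C)cc1O[Si](C(C)C)(C(C)C)C(C)C
F2 | step 6 | 2-[2,4-bis(triisopropylsilyloxy)phenyl]acetaldehyde | O=CCc1ccc(O[Si](C(C)C)(C(C)C)C(C)C)cc1O[Si](C(C)C)(C(C)C)C(C)C
F3 | step 6 | dichloro[2,4,6-tris(methoxymethoxy)-3,5-bis(3-methylbut-2-enyl)phenyl]cerium | Cl[Ce](Cl)c1c(OCOC)c(CC=C(C)C)c(OCOC)c(CC=C(C)C)c1OCOC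
F4 | step 6 | 2-[2,4-bis(triisopropylsilyloxy)phenyl]-1-[2,4,6-tris(methoxymethoxy)-3,5-bis(3-methylbut-2-enyl)phenyl]ethan-1-ol (racemic) | COCOc1c(CC=C(C)C)c(OCOC)c(CC=C(C)C)c(OCOC)c1C(O)Cc1ccc(O[Si](C(C)C)(C(C)C)C(C)C)cc1O[Si](C(C)C)(C(C)C)C(C)C
F5 | step 7 | 2-[2,4-bis(triisopropylsilyloxy)phenyl]-4,4,4-trifluoro-1-[2,4,6-tris(methoxymethoxy)-3,5-bis(3-methylbut-2-enyl)phenyl]butane-1,3-dione (racemic) | COCOc1c(CC=C(C)C)c(OCOC)c(CC=C(C)C)c(OCOC)c1C(=O)C(C(=O)C(F)(F)F)c1ccc(O[Si](C(C)C)(C(C)C)C(C)C)cc1O[Si](C(C)C)(C(C)C)C(C)C
F6 | step 9 | 3-[2,4-bis(triisopropylsilyloxy)phenyl]-5,7-bis(methoxymethoxy)-6,8-bis(3-methylbut-2-enyl)-4H-chromen-4-one | COCOc1c(CC=C(C)C)c(OCOC)c(CC=C(C)C)c2occ(-c3ccc(O[Si](C(C)C)(C(C)C)C(C)C)cc3O[Si](C(C)C)(C(C)C)C(C)C)c(=O)c12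
F7 | step 9 | 3-[2,4-bis(triisopropylsilyloxy)phenyl]-5,7-bis(trimethylsilyloxy)-6,8-bis(3-methylbut-2-enyl)-4H-chromen-4-one | C[Si](C)(C)Oc1c(CC=C(C)C)c(O[Si](C)(C)C)c(CC=C(C)C)c2occ(-c3ccc(O[Si](C(C)C)(C(C)C)C(C)C)cc3O[Si](C(C)C)(C(C)C)C(C)C)c(=O)c12
A1 | alternative 1 | 5,7-bis(allyloxy)-3-[2,4-bis(methoxymethoxy)phenyl]-4H-chromen-4-one | C=CCOc1cc(OCC=C)c2c(c1)occ(-c1ccc(OCOC)cc1OCOC)c2=O
A2 | alternative 1 | 6,8-diallyl-5,7-dihydroxy-3-[2,4-bis(methoxymethoxy)phenyl]-4H-chromen-4-one | C=CCc1c(O)c(CC=C)c2occ(-c3ccc(OCOC)cc3OCOC)c(=O)c2c1O
A3 | alternative 2 | (E)-1-[2,4-bis(benzyloxy)-6-hydroxyphenyl]-3-[2,4-bis(benzyloxy)phenyl]prop-2-en-1-one | O=C(/C=C/c1ccc(OCc2ccccc2)cc1OCc1ccccc1)c1c(O)cc(OCc2ccccc2)cc1OCc1ccccc1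
A4 | alternative 2 | 5,7-bis(benzyloxy)-3-[2,4-bis(benzyloxy)phenyl]-4H-chromen-4-one | O=c1c(-c2ccc(OCc3ccccc3)cc2OCc2ccccc2)coc2cc(OCc3ccccc3)cc(OCc3ccccc3)c12
A5 | alternative 3 | 3-{[3,5-bis(allyloxy)phenoxy]methylene}-2-oxo-2,3-dihydrobenzofuran-6-yl acetate | CC(=O)Oc1ccc2c(c1)OC(=O)C2=COc1cc(OCC=C)cc(OCC=C)c1
A6 | alternative 3 | 4-[5,7-bis(allyloxy)-4-oxo-4H-chromen-3-yl]-3-hydroxyphenyl acetate | C=CCOc1cc(OCC=C)c2c(c1)occ(-c1ccc(OC(C)=O)cc1O)c2=O
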